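The second is our unit: we ask how many seconds the starting material lasts and how many the catalyst needs to appear.

common to all: starting material 20 mM; reagent 18.0 mM (fed, over 6.0 s); precatalyst 3.0 mM; time 2.5 min

| charge | temperature |
|---|---|
| west | 0 °C |
| south-east | 25 °C |
| south-west | 50 °C |

    catalyst intermediate A ⇌ catalyst intermediate B (K1 = 2.0, k1 = 0.15 s⁻¹, Ea1 = 71.0 kJ mol⁻¹, ΔH1 = −22.0 kJ mol⁻¹)
    catalyst intermediate C → free catalyst + target (k2 = 0.26 s⁻¹, Ea2 = 64.0 kJ mol⁻¹)
    precatalyst → free catalyst (k3 = 0.0016 s⁻¹, Ea3 = 81.0 kJ mol⁻¹)
    reagent + free catalyst → catalyst intermediate A (k4 = 15 L mol⁻¹ s⁻¹, Ea4 = 51.0 kJ mol⁻¹)
    starting material + catalyst intermediate B → catalyst intermediate C (k5 = 75 L mol⁻¹ s⁻¹, Ea5 = 36.0 kJ mol⁻¹)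
    2 starting material → self-condensation product (k6 = 1.1 L mol⁻¹ s⁻¹, Ea6 = 55.0 kJ mol⁻¹)
    (constants at 0 °C)

- percent here means starting material units held: one self-condensation product counts as two
- a step written with two of one species runs at k times the square of its concentration and takes two of it each time
- at 0 °C the constants are as listed, elsewhere as the activation energies and enthalpies make them

- the flask with the highest amount of target, in percent of the starting material charged ("all alike" if they lie within 1.5 percentage points) (west / south-east / south-west / all alike)
- final target, as a percentage of the starting material charged, in west
- final target, as a percentage of the starting material charged, in south-east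
- final target, as a percentage of the starting material charged, in south-west

We reckon the two outer flasks from the constants and charges above, solving early and late times and joining them.

1. In south-west, catalyst intermediate B holds the equilibrium share f = 30.9% of intermediates A and B together. Of the three rungs we reckon, the A ⇌ B exchange is the fastest, with a relaxation time of 0.0163 s.

2. Next in south-west comes the starting material. Its first half-life by self-condensation is τ = 0.536 s.

3. Slower in south-west is precatalyst release, with a time of 2.51 s, longer than τ. The starting material therefore starts to condense before much catalyst exists.

4. Now we solve both ends. Let b be twice the self-condensation constant, a the constant of capture by catalyst intermediate B, and g the product of f, the release constant and the precatalyst charge. Early on, B grows as g·t. Once t exceeds τ, we let self-condensation set the starting material at about 1/(b·t). Target then forms at the steady rate a·g/b. Capture is pseudo-first-order, and it takes over at t* = 1/√(a·g).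

5. Joining the ends gives the capture yield P* = √(a·g)/b, the target made before the starting material is gone. In south-west, t* = 1.76 s and P* = 6.08 mM, or 30.4% of the charge. We ignored the reagent feed, which lasts 6.0 s, longer than t*, so we expect to read high.

6. In west, t* = 64.5 s and P* = 7.04 mM, or 35.2%, which is 4.8 percentage points above south-west. But the release time there is 10.4 min, longer than the run, and 21.3% of the precatalyst is released by the end. West is short of time, so we expect it to fall well below its P*.

7. South-east lies near the middle of the outer flasks on a scale of reciprocal temperature, so we take its t* roughly as the geometric mean of theirs, 10.7 s. That is longer than the feed and shorter than the run. We expect its P* to lie between those of the outer flasks, so above the 30.4% of south-west. On this rough ground we commit to south-east as the best.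

The forecast also names south-east, with 10.5%, 22% and 18% for west, south-east and south-west, judging that “25 °C looks like the best compromise”.

The simulation gives south-east, with 10.6% in west, 20.9% in south-east and 17.1% in south-west.

South-west reached 0.563 of its P*, so our reckoning did read high. In south-west at 0.00634 min, self-condensation used starting material 230 times as fast as capture did. Half of its turnover was done by 0.380 s, earlier than the 0.0503 min at which half of the catalyst capture by reagent was done.

Take the neighbour like south-west but with 1.2 mM of precatalyst. P* goes as the square root of the charge, giving 19.2%, and the same ratio turns this into 10.8%. The computed result is 12.7%, somewhat more than that.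

The constants are those of an exercise.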